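**Strategy**

Everything rests on disconnecting the cyclobutane between ring C4 (the CH2) and ring C1 (the CH bearing the exocyclic CH2 to the core). The key step exploits that C1 and its exocyclic CH2 together are a masked vinyl group on the gem-dimethyl carbon C2: Cu–Bpin adds across this vinyl group of an acyclic (S)-mesylate, made by an enantioselective Ireland–Claisen rearrangement, and the secondary alkylcopper displaces the primary mesylate on C4. One operation thus closes the four-membered ring, sets its second stereocentre and leaves boron on the exocyclic CH2. B-alkyl Suzuki coupling to an iodinated chromanone–dihydrocoumarin, dearomative prenylation and lactone hydrolysis finish the target.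

Key step: step 5

Assumption (chemistry): in the reagent- or ligand-controlled steps 7 and 9 the enantiomer of the chiral reagent named is taken, by analogy with the parent reactions, to give the configuration drawn; the antipode of each is equally available. In steps 2 and 13 the enantiomer of the reagent or ligand, each available in both hands, is chosen so that the drawn product is formed.

**Route**

Step 1
Reactants: 1 3-methylbut-3-enoic acid; 2 3-methylbut-2-en-1-ol (prenol)
Product: 3 3-methylbut-2-en-1-yl 3-methylbut-3-enoate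
Conditions: DCC, DMAP (5 mol%), CH2Cl2, 0 °C → rt
Reagents that add atoms: none
Why: Steglich esterification under mild, nearly neutral conditions should give the prenyl ester without moving the β,γ-double bond into conjugation.

Step 2
Reactants: 3 3-methylbut-2-en-1-yl 3-methylbut-3-enoate
Product: 5 (2S)-3,3-dimethyl-2-(prop-1-en-2-yl)pent-4-enoic acid, via boron ketene acetal 4 (not isolated)
Conditions: trans-2-bromo-4,5-diphenyl-1,3-bis{[3,5-bis(trifluoromethyl)phenyl]sulfonyl}-1,3,2-diazaborolidine (1.2 equiv, enantiomer giving the (2S) acid), i-Pr2NEt, CH2Cl2, −78 °C → 4 °C; then H2O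
Reagents that add atoms: none
Why: Soft enolisation gives the chiral O-boron ketene acetal 4, which should undergo the Ireland–Claisen [3,3] rearrangement through a chair transition state onto the dimethyl-substituted allyl terminus, the C2-symmetric bis-sulfonamide on boron shielding one face of the ketene acetal and so setting the α-stereocentre (S).

Step 3
Reactants: 5 (2S)-3,3-dimethyl-2-(prop-1-en-2-yl)pent-4-enoic acid
Product: 6 (2S)-3,3-dimethyl-2-(prop-1-en-2-yl)pent-4-en-1-ol
Conditions: LiAlH4, Et2O, 0 °C → rt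
Reagents that add atoms: none
Why: Hydride reduction of the acid to the primary alcohol; the carboxylate is not enolised, so the stereocentre should be retained.

Step 4
Reactants: 6 (2S)-3,3-dimethyl-2-(prop-1-en-2-yl)pent-4-en-1-ol
Product: 7 (2S)-3,3-dimethyl-2-(prop-1-en-2-yl)pent-4-en-1-yl methanesulfonate
Conditions: MsCl, Et3N, CH2Cl2, −10 °C
Reagents that add atoms: methanesulfonyl chloride (MsCl), CS(=O)(=O)Cl
Why: O-Sulfonylation of the primary alcohol; no bond to the stereocentre is broken.

Step 5
Reactants: 7 (2S)-3,3-dimethyl-2-(prop-1-en-2-yl)pent-4-en-1-yl methanesulfonate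
Product: 9 2-{[(1S,3S)-2,2-dimethyl-3-(prop-1-en-2-yl)cyclobutyl]methyl}-4,4,5,5-tetramethyl-1,3,2-dioxaborolane (cis), via β-boryl alkylcopper 8 (not isolated)
Conditions: CuCl (10 mol%), Xantphos (10 mol%), KOt-Bu (1.2 equiv), B2pin2 (1.3 equiv), THF, 30 °C
Reagents that add atoms: bis(pinacolato)diboron (B2pin2), CC1(C)OB(OC1(C)C)B1OC(C)(C)C(C)(C)O1
Why: Xantphos–Cu–Bpin, formed from CuCl, KOt-Bu and B2pin2, adds syn across the monosubstituted vinyl group with boron on the terminal carbon and copper on the internal one, and the secondary alkylcopper 8 then displaces the primary mesylate intramolecularly with retention at the C–Cu carbon, which forms the ring CH2–CH bond and closes the cyclobutane. The closest known reaction type is the borylative exo-cyclisation of ω-alkenyl halides and sulfonates catalysed by monovalent copper, which gives (cyclobutylmethyl)boronates. The ring closes in the 4-exo-tet mode, helped by the gem-dialkyl effect of the quaternary carbon between the two reacting carbons. The new stereocentre (the ring CH that carries CH2Bpin) is set in the borylcupration by 1,3-induction from the existing S centre, copper being expected to enter anti to the branched CH(isopropenyl)CH2OMs group, and the cis outcome is reinforced in the ring closure, where CH2Bpin and isopropenyl can both sit pseudo-equatorial on the puckered ring; the existing centre is untouched. The step needs chemoselectivity for the vinyl over the isopropenyl alkene and for alkene addition over direct borylation of the mesylate: a 1,1-disubstituted unactivated alkene is a far poorer partner for borylcupration, and the β-branched sulfonate is slow in intermolecular substitution and inert to single-electron reduction. The exocyclic CH2 emerges as a C–B bond, ready for coupling to the core.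

Step 6
Reactants: 10 5,7-dihydroxy-2H-chromen-2-one (5,7-dihydroxycoumarin)
Product: 11 5-hydroxy-7-methoxy-2H-chromen-2-one
Conditions: MeI (1.05 equiv), K2CO3 (1.1 equiv), acetone, rt
Reagents that add atoms: iodomethane (MeI), CI
Why: Williamson O-methylation of the more acidic and unhindered 7-OH (its phenoxide is para-quinoid conjugated with the pyranone carbonyl), one equivalent of base and MeI leaving the 5-OH free.

Step 7
Reactants: 11 5-hydroxy-7-methoxy-2H-chromen-2-one; 12 phenylboronic acid
Product: 13 (4S)-5-hydroxy-7-methoxy-4-phenyl-3,4-dihydro-2H-chromen-2-one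
Conditions: Rh(acac)(C2H4)2 (3 mol%), (S)-SEGPHOS (3.3 mol%), 12 (5 equiv), dioxane/H2O 10:1, 60 °C
Reagents that add atoms: none
Why: Rhodium-catalysed asymmetric 1,4-addition of the arylboronic acid to the coumarin (aryl–rhodium insertion, then protonation by water), the (S)-SEGPHOS complex of monovalent rhodium setting the benzylic stereocentre (S).

Step 8
Reactants: 13 (4S)-5-hydroxy-7-methoxy-4-phenyl-3,4-dihydro-2H-chromen-2-one; 14 (2E)-2-methylbut-2-enoyl chloride (tigloyl chloride)
Product: 15 (4S)-5-hydroxy-7-methoxy-6-[(2E)-2-methylbut-2-enoyl]-4-phenyl-3,4-dihydro-2H-chromen-2-one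
Conditions: AlCl3 (3 equiv), PhNO2, 0 °C → rt; then ice/1 M HCl
Reagents that add atoms: none
Why: Friedel–Crafts C-acylation ortho to the free phenol (chelated o-hydroxyaryl ketone); acylation at the other free ring position would give the same compound after migration of the lactone to the second oxygen flanking the benzylic carbon, so the regiochemistry is self-correcting, and the low temperature should keep the enone from closing prematurely.

Step 9
Reactants: 15 (4S)-5-hydroxy-7-methoxy-6-[(2E)-2-methylbut-2-enoyl]-4-phenyl-3,4-dihydro-2H-chromen-2-one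
Product: 16 (2R,3S,10S)-5-methoxy-2,3-dimethyl-10-phenyl-2,3,9,10-tetrahydro-4H,8H-pyrano[2,3-f]chromene-4,8-dione (cis-2,3-dimethylchromanone fused to the dihydrocoumarin)
Conditions: (−)-quinine (20 mol%), PhCl, rt
Reagents that add atoms: none
Why: Intramolecular oxa-Michael addition of the only free phenol to the tigloyl enone under bifunctional cinchona-alkaloid catalysis (quinuclidine nitrogen as base, C9–OH as hydrogen-bond donor), which sets C2 (R), kinetic protonation of the enol giving mainly the cis isomer; the methyl ether forces the pyranone oxygen to end next to the benzylic carbon.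

Step 10
Reactants: 16 (2R,3S,10S)-5-methoxy-2,3-dimethyl-10-phenyl-2,3,9,10-tetrahydro-4H,8H-pyrano[2,3-f]chromene-4,8-dione
Product: 17 (2R,3R,10S)-5-hydroxy-2,3-dimethyl-10-phenyl-2,3,9,10-tetrahydro-4H,8H-pyrano[2,3-f]chromene-4,8-dione (trans-2,3-dimethyl)
Conditions: MgI2 (3 equiv), toluene/Et2O, 80 °C; then 1 M HCl
Reagents that add atoms: none
Why: Chelation-assisted SN2 demethylation by iodide of the methyl ether peri to the chromanone carbonyl, with epimerisation at C3 through the magnesium enolate to the more stable trans-diequatorial (2R,3R) isomer; C2 and the benzylic centre are not touched.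

Step 11
Reactants: 17 (2R,3R,10S)-5-hydroxy-2,3-dimethyl-10-phenyl-2,3,9,10-tetrahydro-4H,8H-pyrano[2,3-f]chromene-4,8-dione
Product: 18 (2R,3R,10S)-5-hydroxy-6-iodo-2,3-dimethyl-10-phenyl-2,3,9,10-tetrahydro-4H,8H-pyrano[2,3-f]chromene-4,8-dione
Conditions: NIS (1.05 equiv), DMF, 0 °C → rt
Reagents that add atoms: N-iodosuccinimide (NIS), O=C1CCC(=O)N1I
Why: Electrophilic aromatic iodination at the only remaining ring C–H, which is ortho to the free phenol.

Step 12
Reactants: 18 (2R,3R,10S)-5-hydroxy-6-iodo-2,3-dimethyl-10-phenyl-2,3,9,10-tetrahydro-4H,8H-pyrano[2,3-f]chromene-4,8-dione; 9 2-{[(1S,3S)-2,2-dimethyl-3-(prop-1-en-2-yl)cyclobutyl]methyl}-4,4,5,5-tetramethyl-1,3,2-dioxaborolane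
Product: 19 (2R,3R,10S)-6-{[(1R,3S)-2,2-dimethyl-3-(prop-1-en-2-yl)cyclobutyl]methyl}-5-hydroxy-2,3-dimethyl-10-phenyl-2,3,9,10-tetrahydro-4H,8H-pyrano[2,3-f]chromene-4,8-dione
Conditions: Pd(OAc)2 (5 mol%), RuPhos (10 mol%), K3PO4 (3 equiv), toluene/H2O 10:1, 80 °C; then 1 M HCl
Reagents that add atoms: none
Why: B-alkyl Suzuki–Miyaura coupling (oxidative addition of the aryl iodide to zerovalent palladium, base-assisted transmetalation of the primary alkylboronate, reductive elimination favoured over β-hydride elimination by the bulky biaryl phosphine); no stereocentre is involved, the phenoxide formed under the base disfavours enolate chemistry at the chromanone, and any lactone opened re-closes on acidic work-up.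

Step 13
Reactants: 19 (2R,3R,10S)-6-{[(1R,3S)-2,2-dimethyl-3-(prop-1-en-2-yl)cyclobutyl]methyl}-5-hydroxy-2,3-dimethyl-10-phenyl-2,3,9,10-tetrahydro-4H,8H-pyrano[2,3-f]chromene-4,8-dione; 20 3-methylbut-2-en-1-yl acetate (prenyl acetate)
Product: 21 (2R,3R,6S,10S)-6-{[(1R,3S)-2,2-dimethyl-3-(prop-1-en-2-yl)cyclobutyl]methyl}-2,3-dimethyl-6-(3-methylbut-2-en-1-yl)-10-phenyl-2,3,9,10-tetrahydro-4H,8H-pyrano[2,3-f]chromene-4,5,8(6H)-trione (dearomatised lactone; C6 is S here and becomes R in the target only through the change in CIP priorities on lactone opening)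
Conditions: Pd2(dba)3 (2.5 mol%), DACH-phenyl bisphosphine ligand [N,N'-trans-cyclohexane-1,2-diylbis(2-diphenylphosphinobenzamide)] (7.5 mol%, enantiomer giving the drawn configuration at C6), Cs2CO3 (1.2 equiv), THF, 0 °C → rt
Reagents that add atoms: none
Why: Tsuji–Trost dearomative C-allylation, in which the phenoxide attacks the unsubstituted terminus of the π-prenyl complex of divalent palladium through its ortho carbon bearing the cyclobutylmethyl group (O-allylation is reversible under palladium catalysis), creating the quaternary stereocentre under control of the chiral ligand pocket, since the remote existing centres offer no useful bias.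

Step 14
Reactants: 21 (2R,3R,6S,10S)-6-{[(1R,3S)-2,2-dimethyl-3-(prop-1-en-2-yl)cyclobutyl]methyl}-2,3-dimethyl-6-(3-methylbut-2-en-1-yl)-10-phenyl-2,3,9,10-tetrahydro-4H,8H-pyrano[2,3-f]chromene-4,5,8(6H)-trione
Product: 22 (3S)-3-[(2R,3R,6R)-6-{[(1R,3S)-2,2-dimethyl-3-(prop-1-en-2-yl)cyclobutyl]methyl}-5-hydroxy-2,3-dimethyl-6-(3-methylbut-2-en-1-yl)-4,7-dioxo-3,4,6,7-tetrahydro-2H-chromen-8-yl]-3-phenylpropanoic acid (target)
Conditions: LiOH (3 equiv), THF/H2O, 0 °C; then 1 M HCl to pH 3
Reagents that add atoms: lithium hydroxide, [Li+].[OH-]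
Why: Saponification of the activated enol lactone; the liberated oxygen becomes the ring C=O of the vinylogous acid, which should tautomerise to the enol chelated to the chromanone carbonyl, and no stereocentre is affected because the quaternary carbon cannot enolise.

**Compound list**

1 | 3-methylbut-3-enoic acid | C=C(C)CC(=O)O | starting material
2 | 3-methylbut-2-en-1-ol (prenol) | CC(C)=CCO | starting material
3 | 3-methylbut-2-en-1-yl 3-methylbut-3-enoate | C=C(C)CC(=O)OCC=C(C)C | intermediate
4 | boron ketene acetal of 3, boron held in the trans-4,5-diphenyl-1,3-bis{[3,5-bis(trifluoromethyl)phenyl]sulfonyl}-1,3,2-diazaborolidine ring (one enantiomer, drawn without stereodescriptors; not isolated) | C=C(C)C=C(OCC=C(C)C)OB1N(S(=O)(=O)c2cc(C(F)(F)F)cc(C(F)(F)F)c2)C(c2ccccc2)C(c2ccccc2)N1S(=O)(=O)c1cc(C(F)(F)F)cc(C(F)(F)F)c1 | intermediate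
5 | (2S)-3,3-dimethyl-2-(prop-1-en-2-yl)pent-4-enoic acid | C=C(C)[C@H](C(=O)O)C(C)(C)C=C | intermediate
6 | (2S)-3,3-dimethyl-2-(prop-1-en-2-yl)pent-4-en-1-ol | C=C(C)[C@H](CO)C(C)(C)C=C | intermediate
7 | (2S)-3,3-dimethyl-2-(prop-1-en-2-yl)pent-4-en-1-yl methanesulfonate | C=C(C)[C@H](COS(C)(=O)=O)C(C)(C)C=C | intermediate
8 | β-boryl secondary alkylcopper from syn addition of Cu–Bpin to the vinyl group of 7 (Cu on C4, Bpin on C5; phosphine ligand omitted; not isolated) | C=C(C)[C@H](COS(C)(=O)=O)C(C)(C)[C@H]([Cu])CB1OC(C)(C)C(C)(C)O1 | intermediate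
9 | 2-{[(1S,3S)-2,2-dimethyl-3-(prop-1-en-2-yl)cyclobutyl]methyl}-4,4,5,5-tetramethyl-1,3,2-dioxaborolane (cis) | CC1(C)OB(C[C@H]2C[C@@H](C(C)=C)C2(C)C)OC1(C)C | intermediate
10 | 5,7-dihydroxy-2H-chromen-2-one | O=c1ccc2c(O)cc(O)cc2o1 | starting material
11 | 5-hydroxy-7-methoxy-2H-chromen-2-one | COc1cc(O)c2ccc(=O)oc2c1 | intermediate
12 | phenylboronic acid | OB(O)c1ccccc1 | starting material
13 | (4S)-5-hydroxy-7-methoxy-4-phenyl-3,4-dihydro-2H-chromen-2-one | COc1cc(O)c2c(c1)OC(=O)C[C@H]2c1ccccc1 | intermediate
14 | (2E)-2-methylbut-2-enoyl chloride | C/C=C(\C)C(=O)Cl | starting material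
15 | (4S)-5-hydroxy-7-methoxy-6-[(2E)-2-methylbut-2-enoyl]-4-phenyl-3,4-dihydro-2H-chromen-2-one | COc1cc2OC(=O)C[C@@H](c3ccccc3)c2c(O)c1C(=O)/C(C)=C/C | intermediate
16 | (2R,3S,10S)-5-methoxy-2,3-dimethyl-10-phenyl-2,3,9,10-tetrahydro-4H,8H-pyrano[2,3-f]chromene-4,8-dione | COc1cc2OC(=O)C[C@@H](c3ccccc3)c2c2O[C@H](C)[C@H](C)C(=O)c12 | intermediate
17 | (2R,3R,10S)-5-hydroxy-2,3-dimethyl-10-phenyl-2,3,9,10-tetrahydro-4H,8H-pyrano[2,3-f]chromene-4,8-dione | Oc1cc2OC(=O)C[C@@H](c3ccccc3)c2c2O[C@H](C)[C@@H](C)C(=O)c12 | intermediate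
18 | (2R,3R,10S)-5-hydroxy-6-iodo-2,3-dimethyl-10-phenyl-2,3,9,10-tetrahydro-4H,8H-pyrano[2,3-f]chromene-4,8-dione | Oc1c(I)c2OC(=O)C[C@@H](c3ccccc3)c2c2O[C@H](C)[C@@H](C)C(=O)c12 | intermediate
19 | (2R,3R,10S)-6-{[(1R,3S)-2,2-dimethyl-3-(prop-1-en-2-yl)cyclobutyl]methyl}-5-hydroxy-2,3-dimethyl-10-phenyl-2,3,9,10-tetrahydro-4H,8H-pyrano[2,3-f]chromene-4,8-dione | Oc1c(C[C@H]3C[C@@H](C(C)=C)C3(C)C)c2OC(=O)C[C@@H](c3ccccc3)c2c2O[C@H](C)[C@@H](C)C(=O)c12 | intermediate
20 | 3-methylbut-2-en-1-yl acetate | CC(=O)OCC=C(C)C | starting material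
21 | (2R,3R,6S,10S)-6-{[(1R,3S)-2,2-dimethyl-3-(prop-1-en-2-yl)cyclobutyl]methyl}-2,3-dimethyl-6-(3-methylbut-2-en-1-yl)-10-phenyl-2,3,9,10-tetrahydro-4H,8H-pyrano[2,3-f]chromene-4,5,8(6H)-trione | C=C(C)[C@@H]1C[C@H](C[C@@]2(CC=C(C)C)C3=C([C@H](c4ccccc4)CC(=O)O3)C3=C(C(=O)[C@H](C)[C@@H](C)O3)C2=O)C1(C)C | intermediate
22 | (3S)-3-[(2R,3R,6R)-6-{[(1R,3S)-2,2-dimethyl-3-(prop-1-en-2-yl)cyclobutyl]methyl}-5-hydroxy-2,3-dimethyl-6-(3-methylbut-2-en-1-yl)-4,7-dioxo-3,4,6,7-tetrahydro-2H-chromen-8-yl]-3-phenylpropanoic acid | C=C(C)[C@@H]1C[C@H](C[C@@]2(CC=C(C)C)C(=O)C([C@@H](CC(=O)O)c3ccccc3)=C3O[C@H](C)[C@@H](C)C(=O)C3=C2O)C1(C)C | target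

**Step count and risks**

Total step count: 14. Longest linear sequence: 9 steps (10 → 22, steps 6–14); the cyclobutane branch is 5 steps (1 → 9) before the convergent step 12.

Steps most likely to fail:

1. Step 5 (key step). Facial discrimination in the borylcupration may be weak, because the controlling centre is 1,3 across a quaternary carbon, so cis and trans cyclobutanes could form together. Addition of Cu–Bpin to the hindered neopentyl-type vinyl group may also be slow enough for base-induced elimination of the mesylate to compete.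
Fallback, from 7 back to 9: the same ring bond is closed by an ester-enolate alkylation, which places the new stereocentre α to a carbonyl group where it can be equilibrated. Chemoselective hydroboration of the monosubstituted vinyl group of 7 (pinacolborane, RhCl(PPh3)3, THF) gives the terminal boronate F1. NaBO3 in THF/H2O oxidises it to the hydroxy mesylate F2, and (C5H5NH)2Cr2O7 in MeOH/DMF converts that into the methyl ester F3. KN(SiMe3)2 in THF at −78 °C → 0 °C closes the ring by 4-exo-tet alkylation to the cyclobutane ester F4, whose cis isomer is enriched by NaOMe/MeOH equilibration and chromatography. LiAlH4 gives the cyclobutylmethanol F5, I2/PPh3/imidazole the iodide F6, and copper-catalysed borylation (CuI, PPh3, LiOMe, B2pin2, DMF) returns 9.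

2. Step 13. Catalyst control over the face of the phenoxide may be incomplete, since the new quaternary centre is remote from every existing stereocentre. Attack through the para carbon, attack at the substituted allyl terminus, or O-allylation that does not re-ionise could also compete.
Fallback, from 19 back to 21: the prenyl group is delivered from oxygen by a [3,3] shift. O-Alkylation of 19 with 3-chloro-3-methylbut-1-yne (CuCl2 cat., DBU, MeCN, 0 °C) gives the 1,1-dimethylpropargyl aryl ether F7. Semi-hydrogenation (H2, Pd/CaCO3 poisoned with Pb(OAc)2, quinoline, EtOAc) gives the 1,1-dimethylallyl aryl ether F8. Heating in toluene (90–110 °C) effects the aromatic Claisen rearrangement onto the ortho carbon that carries the cyclobutylmethyl group, giving 21; this fixes the regiochemistry, but the two C6 epimers would then have to be separated by chromatography.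

3. Step 2. The [3,3] shift of the hindered prenyl ketene acetal may be slow at the temperature needed for high selectivity, enantioselectivity may erode on warming, and the β,γ-unsaturated ester may isomerise to the conjugated ester before enolisation.
Fallback, from 3 back to 6: the rearrangement is run in its racemic silyl form and the enantiomers are parted on a chiral auxiliary. LiN(i-Pr)2 and Me3SiCl in THF (−78 °C → 60 °C) convert 3 through the trimethylsilyl ketene acetal F9 into the racemic acid F10. Activation (t-BuCOCl, Et3N) and acylation of lithiated (S)-4-benzyl-1,3-oxazolidin-2-one (n-BuLi) give the (2S)-acyl imide F11 and the (2R)-acyl imide F12, which are separated by chromatography. LiBH4 (Et2O, H2O, 0 °C) cleaves F11 to alcohol 6 with recovery of the auxiliary.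

**Further compounds**

F1 | step 5 | (2S)-3,3-dimethyl-2-(prop-1-en-2-yl)-5-(4,4,5,5-tetramethyl-1,3,2-dioxaborolan-2-yl)pentyl methanesulfonate | CC1(C)OB(CCC(C)(C)[C@H](C(C)=C)COS(C)(=O)=O)OC1(C)C
F2 | step 5 | (2S)-5-hydroxy-3,3-dimethyl-2-(prop-1-en-2-yl)pentyl methanesulfonate | OCCC(C)(C)[C@H](C(C)=C)COS(C)(=O)=O
F3 | step 5 | methyl (4S)-3,3,5-trimethyl-4-[(methylsulfonyloxy)methyl]hex-5-enoate | COC(=O)CC(C)(C)[C@H](C(C)=C)COS(C)(=O)=O
F4 | step 5 | methyl (1S,3S)-2,2-dimethyl-3-(prop-1-en-2-yl)cyclobutane-1-carboxylate | COC(=O)[C@H]1C[C@@H](C(C)=C)C1(C)C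
F5 | step 5 | [(1S,3S)-2,2-dimethyl-3-(prop-1-en-2-yl)cyclobutyl]methanol | OC[C@H]1C[C@@H](C(C)=C)C1(C)C
F6 | step 5 | (1S,3S)-1-(iodomethyl)-2,2-dimethyl-3-(prop-1-en-2-yl)cyclobutane | IC[C@H]1C[C@@H](C(C)=C)C1(C)C
F7 | step 13 | 5-O-(2-methylbut-3-yn-2-yl) ether of 19 | C#CC(C)(C)Oc1c(C[C@H]3C[C@@H](C(C)=C)C3(C)C)c2OC(=O)C[C@@H](c3ccccc3)c2c2O[C@H](C)[C@@H](C)C(=O)c12
F8 | step 13 | 5-O-(2-methylbut-3-en-2-yl) ether of 19 | C=CC(C)(C)Oc1c(C[C@H]3C[C@@H](C(C)=C)C3(C)C)c2OC(=O)C[C@@H](c3ccccc3)c2c2O[C@H](C)[C@@H](C)C(=O)c12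
F9 | step 2 | trimethylsilyl ketene acetal of 3 (not isolated) | C=C(C)C=C(OCC=C(C)C)O[Si](C)(C)C
F10 | step 2 | racemic 3,3-dimethyl-2-(prop-1-en-2-yl)pent-4-enoic acid | C=C(C)C(C(=O)O)C(C)(C)C=C
F11 | step 2 | (4S)-4-benzyl-3-[(2S)-3,3-dimethyl-2-(prop-1-en-2-yl)pent-4-enoyl]-1,3-oxazolidin-2-one | O=C1OC[C@H](Cc2ccccc2)N1C(=O)[C@@H](C(C)=C)C(C)(C)C=C
F12 | step 2 | (4S)-4-benzyl-3-[(2R)-3,3-dimethyl-2-(prop-1-en-2-yl)pent-4-enoyl]-1,3-oxazolidin-2-one | O=C1OC[C@H](Cc2ccccc2)N1C(=O)[C@H](C(C)=C)C(C)(C)C=C
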